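**Plan**

- Each half is numbered C1 (benzylic carbon bearing the carbamate), C2 (methyl-bearing), C3–C6 (methylenes), C7 (benzylic carbon bearing side chain C8–C11, C11 = CHCl2).
- Retrosynthetic cuts: first both C7–C8 bonds (the C7–H bonds stand where boron was), then both C4–C5 bonds of the 22-membered [7.7]paracyclophane ring, then in the monomer C6–C7, aryl–C7, C3–C4 and C1–C2.
- Enabling feature: C7 is a tertiary benzylic C–H centre bonded to the resorcinol ring carbon lying between the two oxygen-bearing ring carbons, to ring methylene C6 and to side-chain C8. It therefore maps onto a secondary benzylic carbinol carbamate (aryl, C6, O, H) that can be lithiated, borylated and alkylated by 1,2-shift.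
- Forward: a 3,5-dioxygenated benzaldehyde gains C1–C4, is formylated between its MOM ethers, allylated and carbamoylated. Head-to-tail olefin metathesis of two monomers closes the only new ring and hydrogenation saturates it. Both side chains are then attached on the ring, boron is exchanged for hydrogen, and the carbamates, CHCl2 groups and phenols are finished.
- Stereochemistry: C1 and C2 come from an auxiliary-controlled syn aldol. C7 comes from a reagent-controlled allylboration to the (S)-carbinol, whose configuration is relayed stereospecifically (retentive borylation, invertive shift, retentive protodeboronation).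

Key step: step 13

Remark: (R)-4-benzyl-3-propionyloxazolidin-2-one, the B-allyldiisopinocampheylborane derived from (+)-α-pinene and trichloroacetyl isocyanate are taken as purchased reagents; "cyclophane" below always means the 22-membered [7.7]paracyclophane core with the phenol oxygens flanking C7.

**Step 1**
Reactants: 1 4-chloro-1,1-dimethoxybutane; 2 2-isopropoxy-4,4,5,5-tetramethyl-1,3,2-dioxaborolane
Product: 4 2-(4,4-dimethoxybutyl)-4,4,5,5-tetramethyl-1,3,2-dioxaborolane, via (4,4-dimethoxybutyl)magnesium chloride 3 (not isolated)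
Conditions: Mg, I2 (cat.), THF, reflux; then 2, THF, −78 °C → rt; aq. NH4Cl
Reagents that add atoms: none
Why: Grignard formation from the primary chloride and borylation by displacement of isopropoxide at boron is the standard entry to primary alkyl pinacol boronates, and the dimethyl acetal is inert to the organomagnesium.

**Step 2**
Reactants: 5 3,5-dihydroxybenzaldehyde
Product: 6 3,5-bis(methoxymethoxy)benzaldehyde
Conditions: MOMCl, iPr2NEt, CH2Cl2, 0 °C → rt
Reagents that add atoms: chloromethyl methyl ether, COCCl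
Why: O-alkylation of both phenols (Williamson-type acetal formation) gives MOM ethers that later direct ring lithiation and come off with mild acid.

**Step 3**
Reactants: 6 3,5-bis(methoxymethoxy)benzaldehyde; 7 (R)-4-benzyl-3-propionyloxazolidin-2-one
Product: 10 (R)-4-benzyl-3-[(2R,3R)-3-[3,5-bis(methoxymethoxy)phenyl]-3-hydroxy-2-methylpropanoyl]oxazolidin-2-one, via Z-dibutylboron enolate 8 (not isolated), via dibutylboron aldolate 9 (not isolated)
Conditions: 7, Bu2BOTf, iPr2NEt, CH2Cl2, 0 °C; then 6, −78 → 0 °C; pH 7 buffer, MeOH, H2O2, 0 °C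
Reagents that add atoms: none
Why: Evans syn aldol, in which the Z-boron enolate reacts through a Zimmerman–Traxler chair on the face away from the benzyl group of the (R)-auxiliary, setting C1 (R) and the syn C2 methyl centre.

**Step 4**
Reactants: 10 syn aldol adduct
Product: 11 (R)-4-benzyl-3-[(2R,3R)-3-[3,5-bis(methoxymethoxy)phenyl]-3-(tert-butyldimethylsilyloxy)-2-methylpropanoyl]oxazolidin-2-one
Conditions: TBSOTf, 2,6-lutidine, CH2Cl2, −78 → 0 °C
Reagents that add atoms: tert-butyldimethylsilyl triflate, CC(C)(C)[Si](C)(C)OS(=O)(=O)C(F)(F)F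
Why: buffered silylation of the secondary benzylic alcohol prevents retro-aldol cleavage and gives a C1 ether that tolerates the later organolithium steps.

**Step 5**
Reactants: 11 silylated aldol adduct
Product: 12 (2S,3R)-3-[3,5-bis(methoxymethoxy)phenyl]-3-(tert-butyldimethylsilyloxy)-2-methylpropan-1-ol
Conditions: LiBH4, MeOH (1 equiv), THF, 0 °C
Reagents that add atoms: none
Why: borohydride reductive cleavage of the N-acyl oxazolidinone gives the primary alcohol (the future C3) without touching C2 and releases the auxiliary.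

**Step 6**
Reactants: 12 primary alcohol
Product: 13 tert-butyl[(1R,2R)-1-[3,5-bis(methoxymethoxy)phenyl]-3-iodo-2-methylpropoxy]dimethylsilane
Conditions: I2, PPh3, imidazole, CH2Cl2, 0 °C → rt
Reagents that add atoms: iodine, II
Why: Appel-type iodination, SN2 displacement of the oxyphosphonium at the primary carbon, involves no stereocentre (the C2 descriptor changes only by priority).

**Step 7**
Reactants: 13 primary iodide
Product: 14 tert-butyl[(1R,2S)-1-[3,5-bis(methoxymethoxy)phenyl]-2-methylpent-4-enyloxy]dimethylsilane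
Conditions: CH2=CHMgBr (excess), CuI (cat.), THF, −30 → 0 °C
Reagents that add atoms: vinylmagnesium bromide, C=C[Mg]Br
Why: copper-catalysed cross-coupling of a primary alkyl iodide with a vinyl Grignard reagent forms C3–C4 and supplies the terminal alkene for ring closure.

**Step 8**
Reactants: 14 aryl alkene
Product: 16 4-[(1R,2S)-1-(tert-butyldimethylsilyloxy)-2-methylpent-4-enyl]-2,6-bis(methoxymethoxy)benzaldehyde, via aryllithium 15 (not isolated)
Conditions: n-BuLi, TMEDA, THF, 0 °C; DMF, 0 °C → rt; H2O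
Reagents that add atoms: N,N-dimethylformamide, CN(C)C=O
Why: directed ortho-metalation occurs at the ring carbon flanked by both MOM ethers (doubly activated and less hindered than the positions next to the branched side chain), and formylation of the aryllithium installs C7.

**Step 9**
Reactants: 16 aryl aldehyde
Product: 18 (1S)-1-{4-[(1R,2S)-1-(tert-butyldimethylsilyloxy)-2-methylpent-4-enyl]-2,6-bis(methoxymethoxy)phenyl}but-3-en-1-ol, via diisopinocampheylborinate 17 (not isolated)
Conditions: B-allyldiisopinocampheylborane [from (+)-α-pinene], Et2O, −78 °C → rt; NaOH, H2O2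
Reagents that add atoms: B-allyldiisopinocampheylborane of the (+)-α-pinene series, C=CCB([C@@H]1C[C@@H]2C[C@H]([C@H]1C)C2(C)C)[C@@H]1C[C@@H]2C[C@H]([C@H]1C)C2(C)C
Why: Brown allylboration through a closed chair transition state, in which the (+)-α-pinene-derived reagent delivers allyl to the Si face of the aryl aldehyde, forms C6–C7 and sets the (S)-carbinol at C7 under reagent control.

**Step 10**
Reactants: 18 homoallylic alcohol; 19 N,N-diisopropylcarbamoyl chloride
Product: 20 (1S)-1-{4-[(1R,2S)-1-(tert-butyldimethylsilyloxy)-2-methylpent-4-enyl]-2,6-bis(methoxymethoxy)phenyl}but-3-enyl N,N-diisopropylcarbamate (monomer)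
Conditions: NaH, THF, 0 °C; then 19, rt → 50 °C
Reagents that add atoms: none
Why: O-acylation of the sodium alkoxide with the carbamoyl chloride installs the directing and leaving group for step 13 without touching the C7–O bond, so the C7 configuration is kept.

**Step 11**
Reactants: 20 monomer carbamate (two molecules)
Product: 21 (E,E)-cyclophane diene biscarbamate (C4=C5 in both bridges; 1R,2S,7S in each half)
Conditions: second-generation Grubbs catalyst, CH2Cl2 (0.01 M), 40 °C, argon purge
Reagents that add atoms: none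
Why: cross-metathesis followed by ring-closing metathesis is reversible for these unhindered alkenes, so open-chain and head-to-head intermediates should funnel to the least strained head-to-tail 22-membered ring, as is known for closely related resorcinol dienes; the alkene geometry is irrelevant because it is removed in step 12.

**Step 12**
Reactants: 21 cyclophane diene
Product: 22 saturated cyclophane bis(C7 N,N-diisopropylcarbamate) (phenols as MOM ethers; C1 oxygens as TBS ethers; 1R,2S,7S in each half)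
Conditions: H2 (3 atm), RhCl(PPh3)3 (cat.), benzene/EtOH, rt
Reagents that add atoms: none
Why: homogeneous rhodium-catalysed hydrogenation saturates the two disubstituted ring alkenes without hydrogenolysis of the benzylic C–O bonds.

**Step 13**
Reactants: 22 saturated cyclophane biscarbamate; 4 side-chain pinacol boronate (two molecules react)
Product: 25 cyclophane bis(C7 tertiary pinacol boronic ester) with both 4,4-dimethoxybutyl chains on C7, via C7,C7'-dilithio biscarbamate 23 (not isolated), via bis(boronate) complex 24 (not isolated)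
Conditions: s-BuLi (2.6 equiv), TMEDA, Et2O, −78 °C; 4 (3.5 equiv), −78 °C; MgBr2·OEt2 in MeOH, −78 °C → rt
Reagents that add atoms: none
Why: s-BuLi, held by the carbamate carbonyl, removes each benzylic C7–H with retention to give a configurationally stable α-carbamoyloxy benzyllithium, which binds the boron of 4 with retention; on warming, C8 shifts from boron to C7 on the side opposite the departing carbamate (1,2-metallate rearrangement), so C7 inverts and the C7–C8 bond forms with boron left on C7. The closest known reaction type is the lithiation–borylation of secondary benzylic carbamates with primary alkyl pinacol boronates to give tertiary boronic esters. No ring is closed; the 22-membered ring only carries the two reacting sites. Each new C7 centre is fixed stereospecifically by the (S)-carbinol configuration installed in step 9, so no induction from neighbouring centres is required. The step needs site selectivity for C7–H over the ring C–H bonds next to the MOM ethers and over C1–H, which complexation of the base at the carbamate should secure because the silyl ethers offer no such contact; it also needs the crowded boronate complexes to rearrange before they dissociate, which MgBr2 in MeOH should secure by accelerating the shift and protonating any benzyllithium set free.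

**Step 14**
Reactants: 25 bis(tertiary boronic ester)
Product: 27 cyclophane C1,C1'-diol with C7–H and 4,4-dimethoxybutyl chains (1R,2S,7S in each half), via bis-TBS ether 26 (not isolated)
Conditions: TBAF·3H2O (excess), toluene, 45 °C; then THF, 45 °C
Reagents that add atoms: none
Why: fluoride-promoted protodeboronation of aryl dialkyl tertiary boronic esters proceeds by front-side protonation of the fluoroboronate with retention, so hydrogen takes the place of boron at C7, and the same reagent then cleaves both C1 silyl ethers.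

**Step 15**
Reactants: 27 cyclophane diol
Product: 29 cyclophane bis(C1 carbamate) bis(dimethyl acetal), via bis(N-trichloroacetylcarbamate) 28 (not isolated)
Conditions: Cl3CC(O)NCO, CH2Cl2, 0 °C; then K2CO3, MeOH, rt
Reagents that add atoms: trichloroacetyl isocyanate, O=C=NC(=O)C(Cl)(Cl)Cl
Why: addition of the secondary alcohols to the acyl isocyanate and methanolysis of the trichloroacetyl group gives the primary carbamates under conditions that leave acetals, MOM ethers and the C1 configuration untouched.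

**Step 16**
Reactants: 29 bis(carbamate) bis(acetal)
Product: 30 cyclophane bis(carbamate) dialdehyde (side chains CH2CH2CH2CHO)
Conditions: AcOH/THF/H2O, 35 °C
Reagents that add atoms: water, O
Why: acid-catalysed hydrolysis of aliphatic dimethyl acetals is much faster than cleavage of aryl MOM ethers, so both aldehydes should be released selectively.

**Step 17**
Reactants: 30 dialdehyde
Product: 32 tetra-MOM-protected tetrachloride (side chains CH2CH2CH2CHCl2), via bis(hydrazone) 31 (not isolated)
Conditions: N2H4·H2O (excess), EtOH, rt, then evaporation; CuCl2, Et3N, MeOH, 0 °C → rt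
Reagents that add atoms: CuCl2 (copper dichloride), Cl[Cu]Cl
Why: condensation to the N-unsubstituted hydrazones followed by oxidative chlorination with divalent copper chloride (hydrazone to diazo compound to gem-dichloride with loss of N2) converts each CHO into CHCl2 under non-acidic conditions that spare MOM ethers and carbamates.

**Step 18**
Reactants: 32 protected tetrachloride
Product: 33 CNP0205627.1
Conditions: 3 M HCl (aq.)/MeOH, 40 °C
Reagents that add atoms: none
Why: acid-catalysed acetal exchange with methanol frees the four phenols; the gem-dichlorides are acid-stable, and the C1 carbamates sit on a benzylic carbon meta to both ring oxygens and are therefore not prone to ionisation.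

**Compound list**

1 | 4-chloro-1,1-dimethoxybutane | COC(CCCCl)OC | starting material
2 | 2-isopropoxy-4,4,5,5-tetramethyl-1,3,2-dioxaborolane | CC(C)OB1OC(C)(C)C(C)(C)O1 | starting material
3 | (4,4-dimethoxybutyl)magnesium chloride, not isolated | COC(OC)CCC[Mg]Cl | intermediate
4 | 2-(4,4-dimethoxybutyl)-4,4,5,5-tetramethyl-1,3,2-dioxaborolane | COC(OC)CCCB1OC(C)(C)C(C)(C)O1 | intermediate
5 | 3,5-dihydroxybenzaldehyde | O=Cc1cc(O)cc(O)c1 | starting material
6 | 3,5-bis(methoxymethoxy)benzaldehyde | COCOc1cc(C=O)cc(OCOC)c1 | intermediate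
7 | (R)-4-benzyl-3-propionyloxazolidin-2-one | CCC(=O)N1[C@H](Cc2ccccc2)COC1=O | starting material
8 | Z-dibutylboron enolate of 7, not isolated | C/C=C(\OB(CCCC)CCCC)N1[C@H](Cc2ccccc2)COC1=O | intermediate
9 | O-dibutylboryl derivative of aldol adduct 10, not isolated | COCOc1cc(cc(OCOC)c1)[C@H](OB(CCCC)CCCC)[C@@H](C)C(=O)N1[C@H](Cc2ccccc2)COC1=O | intermediate
10 | (R)-4-benzyl-3-[(2R,3R)-3-[3,5-bis(methoxymethoxy)phenyl]-3-hydroxy-2-methylpropanoyl]oxazolidin-2-one | COCOc1cc(cc(OCOC)c1)[C@H](O)[C@@H](C)C(=O)N1[C@H](Cc2ccccc2)COC1=O | intermediate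
11 | (R)-4-benzyl-3-[(2R,3R)-3-[3,5-bis(methoxymethoxy)phenyl]-3-(tert-butyldimethylsilyloxy)-2-methylpropanoyl]oxazolidin-2-one | COCOc1cc(cc(OCOC)c1)[C@H](O[Si](C)(C)C(C)(C)C)[C@@H](C)C(=O)N1[C@H](Cc2ccccc2)COC1=O | intermediate
12 | (2S,3R)-3-[3,5-bis(methoxymethoxy)phenyl]-3-(tert-butyldimethylsilyloxy)-2-methylpropan-1-ol | COCOc1cc(cc(OCOC)c1)[C@H](O[Si](C)(C)C(C)(C)C)[C@@H](C)CO | intermediate
13 | tert-butyl[(1R,2R)-1-[3,5-bis(methoxymethoxy)phenyl]-3-iodo-2-methylpropoxy]dimethylsilane | COCOc1cc(cc(OCOC)c1)[C@H](O[Si](C)(C)C(C)(C)C)[C@@H](C)CI | intermediate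
14 | tert-butyl[(1R,2S)-1-[3,5-bis(methoxymethoxy)phenyl]-2-methylpent-4-enyloxy]dimethylsilane | COCOc1cc(cc(OCOC)c1)[C@H](O[Si](C)(C)C(C)(C)C)[C@@H](C)CC=C | intermediate
15 | aryllithium of 14, lithium on the ring carbon between the two MOM ethers, not isolated | [Li]c1c(OCOC)cc(cc1OCOC)[C@H](O[Si](C)(C)C(C)(C)C)[C@@H](C)CC=C | intermediate
16 | 4-[(1R,2S)-1-(tert-butyldimethylsilyloxy)-2-methylpent-4-enyl]-2,6-bis(methoxymethoxy)benzaldehyde | O=Cc1c(OCOC)cc(cc1OCOC)[C@H](O[Si](C)(C)C(C)(C)C)[C@@H](C)CC=C | intermediate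
17 | O-diisopinocampheylboryl derivative of alcohol 18, not isolated | C=CC[C@H](OB([C@@H]2C[C@@H]3C[C@H]([C@H]2C)C3(C)C)[C@@H]2C[C@@H]3C[C@H]([C@H]2C)C3(C)C)c1c(OCOC)cc(cc1OCOC)[C@H](O[Si](C)(C)C(C)(C)C)[C@@H](C)CC=C | intermediate
18 | (1S)-1-{4-[(1R,2S)-1-(tert-butyldimethylsilyloxy)-2-methylpent-4-enyl]-2,6-bis(methoxymethoxy)phenyl}but-3-en-1-ol | C=CC[C@H](O)c1c(OCOC)cc(cc1OCOC)[C@H](O[Si](C)(C)C(C)(C)C)[C@@H](C)CC=C | intermediate
19 | N,N-diisopropylcarbamoyl chloride | CC(C)N(C(C)C)C(Cl)=O | starting material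
20 | (1S)-1-{4-[(1R,2S)-1-(tert-butyldimethylsilyloxy)-2-methylpent-4-enyl]-2,6-bis(methoxymethoxy)phenyl}but-3-enyl N,N-diisopropylcarbamate | C=CC[C@H](OC(=O)N(C(C)C)C(C)C)c1c(OCOC)cc(cc1OCOC)[C@H](O[Si](C)(C)C(C)(C)C)[C@@H](C)CC=C | intermediate
21 | cyclophane (E,E)-diene: C4=C5 double bond in each bridge, N,N-diisopropylcarbamate on each C7, TBS ether on each C1, methyl on each C2, four MOM ethers; (1R,2S,7S) in both halves | C[C@H]1C/C=C/C[C@H](OC(=O)N(C(C)C)C(C)C)c2c(OCOC)cc(cc2OCOC)[C@H](O[Si](C)(C)C(C)(C)C)[C@@H](C)C/C=C/C[C@H](OC(=O)N(C(C)C)C(C)C)c2c(OCOC)cc(cc2OCOC)[C@@H]1O[Si](C)(C)C(C)(C)C | intermediate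
22 | saturated cyclophane: N,N-diisopropylcarbamate on each C7, TBS ether on each C1, methyl on each C2, four MOM ethers; (1R,2S,7S) in both halves | C[C@H]1CCCC[C@H](OC(=O)N(C(C)C)C(C)C)c2c(OCOC)cc(cc2OCOC)[C@H](O[Si](C)(C)C(C)(C)C)[C@@H](C)CCCC[C@H](OC(=O)N(C(C)C)C(C)C)c2c(OCOC)cc(cc2OCOC)[C@@H]1O[Si](C)(C)C(C)(C)C | intermediate
23 | C7,C7'-dilithio derivative of 22 (lithium in place of each C7–H), not isolated | C[C@H]1CCCC[C@]([Li])(OC(=O)N(C(C)C)C(C)C)c2c(OCOC)cc(cc2OCOC)[C@H](O[Si](C)(C)C(C)(C)C)[C@@H](C)CCCC[C@]([Li])(OC(=O)N(C(C)C)C(C)C)c2c(OCOC)cc(cc2OCOC)[C@@H]1O[Si](C)(C)C(C)(C)C | intermediate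
24 | dilithium bis(boronate) complex: each C7 bonded to a tetracoordinate pinacolato(4,4-dimethoxybutyl)borate, carbamates still on C7, not isolated | C[C@H]1CCCC[C@]([B-]3(CCCC(OC)OC)OC(C)(C)C(C)(C)O3)(OC(=O)N(C(C)C)C(C)C)c2c(OCOC)cc(cc2OCOC)[C@H](O[Si](C)(C)C(C)(C)C)[C@@H](C)CCCC[C@]([B-]3(CCCC(OC)OC)OC(C)(C)C(C)(C)O3)(OC(=O)N(C(C)C)C(C)C)c2c(OCOC)cc(cc2OCOC)[C@@H]1O[Si](C)(C)C(C)(C)C.[Li+].[Li+] | intermediate
25 | cyclophane bis(tertiary pinacol boronic ester): each C7 carries Bpin and a 4,4-dimethoxybutyl chain, TBS ethers on C1, four MOM ethers; (1R,2S,7S) in both halves | C[C@H]1CCCC[C@@](B3OC(C)(C)C(C)(C)O3)(CCCC(OC)OC)c2c(OCOC)cc(cc2OCOC)[C@H](O[Si](C)(C)C(C)(C)C)[C@@H](C)CCCC[C@@](B3OC(C)(C)C(C)(C)O3)(CCCC(OC)OC)c2c(OCOC)cc(cc2OCOC)[C@@H]1O[Si](C)(C)C(C)(C)C | intermediate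
26 | cyclophane with C7–H and 4,4-dimethoxybutyl on each C7, TBS ethers on C1, four MOM ethers; (1R,2S,7S) in both halves; not isolated in step 14 | C[C@H]1CCCC[C@@H](CCCC(OC)OC)c2c(OCOC)cc(cc2OCOC)[C@H](O[Si](C)(C)C(C)(C)C)[C@@H](C)CCCC[C@@H](CCCC(OC)OC)c2c(OCOC)cc(cc2OCOC)[C@@H]1O[Si](C)(C)C(C)(C)C | intermediate
27 | cyclophane C1,C1'-diol with 4,4-dimethoxybutyl on each C7, four MOM ethers; (1R,2S,7S) in both halves | C[C@H]1CCCC[C@@H](CCCC(OC)OC)c2c(OCOC)cc(cc2OCOC)[C@H](O)[C@@H](C)CCCC[C@@H](CCCC(OC)OC)c2c(OCOC)cc(cc2OCOC)[C@@H]1O | intermediate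
28 | bis(N-trichloroacetylcarbamate) of 27, not isolated | C[C@H]1CCCC[C@@H](CCCC(OC)OC)c2c(OCOC)cc(cc2OCOC)[C@H](OC(=O)NC(=O)C(Cl)(Cl)Cl)[C@@H](C)CCCC[C@@H](CCCC(OC)OC)c2c(OCOC)cc(cc2OCOC)[C@@H]1OC(=O)NC(=O)C(Cl)(Cl)Cl | intermediate
29 | cyclophane bis(C1 carbamate, OCONH2) with 4,4-dimethoxybutyl on each C7, four MOM ethers; (1R,2S,7S) in both halves | C[C@H]1CCCC[C@@H](CCCC(OC)OC)c2c(OCOC)cc(cc2OCOC)[C@H](OC(N)=O)[C@@H](C)CCCC[C@@H](CCCC(OC)OC)c2c(OCOC)cc(cc2OCOC)[C@@H]1OC(N)=O | intermediate
30 | cyclophane bis(C1 carbamate) dialdehyde (4-oxobutyl on each C7), four MOM ethers; (1R,2S,7S) in both halves | C[C@H]1CCCC[C@@H](CCCC=O)c2c(OCOC)cc(cc2OCOC)[C@H](OC(N)=O)[C@@H](C)CCCC[C@@H](CCCC=O)c2c(OCOC)cc(cc2OCOC)[C@@H]1OC(N)=O | intermediate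
31 | bis(hydrazone) of 30, not isolated | C[C@H]1CCCC[C@@H](CCCC=NN)c2c(OCOC)cc(cc2OCOC)[C@H](OC(N)=O)[C@@H](C)CCCC[C@@H](CCCC=NN)c2c(OCOC)cc(cc2OCOC)[C@@H]1OC(N)=O | intermediate
32 | cyclophane bis(C1 carbamate) with 4,4-dichlorobutyl on each C7, four MOM ethers; (1R,2S,7S) in both halves | C[C@H]1CCCC[C@@H](CCCC(Cl)Cl)c2c(OCOC)cc(cc2OCOC)[C@H](OC(N)=O)[C@@H](C)CCCC[C@@H](CCCC(Cl)Cl)c2c(OCOC)cc(cc2OCOC)[C@@H]1OC(N)=O | intermediate
33 | CNP0205627.1: cyclophane with OCONH2 on each C1, methyl on each C2, 4,4-dichlorobutyl on each C7, free phenols flanking each C7; (1R,2S,7S) in both halves | C[C@H]1CCCC[C@@H](CCCC(Cl)Cl)c2c(O)cc(cc2O)[C@H](OC(N)=O)[C@@H](C)CCCC[C@@H](CCCC(Cl)Cl)c2c(O)cc(cc2O)[C@@H]1OC(N)=O | target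

**Step count and risks**

Total step count: 18. Longest linear sequence: 17 steps (steps 2–18, from 5); step 1 makes the side-chain boronate.

Steps most likely to fail:

1. Step 13. The twofold benzylic deprotonation may stall on the ring, because the C7–H bonds are likely to lie near the arene plane between the two MOM ethers, which lowers their kinetic acidity. Ring lithiation next to a MOM ether, or dissociation of the crowded boronate complexes before the shift, could then take over. Fallback: attach the side chain before ring closure. Setting out from monomer 20, one lithiation–borylation with 4 under the conditions of step 13 should give the open-chain tertiary boronic ester F1. TBAF·3H2O (toluene, then THF, 45 °C) should exchange boron for hydrogen with retention and free the C1 hydroxyl to give diene alcohol F2. Cyclodimerisation with the second-generation Grubbs catalyst should give cyclophane diene diol F3, and hydrogenation over RhCl(PPh3)3 comes back to the route at 27.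

2. Step 14. Protonolysis of the C7–B bonds may be too slow at the crowded, electron-rich benzylic carbon, so that desilylation and base-mediated degradation outrun it and the boron stays on C7. Fallback: build the C7–H centre without boron. Setting out from aldehyde 16, Horner–Wadsworth–Emmons olefination with (R)-3-[2-(diethoxyphosphoryl)acetyl]-4-phenyloxazolidin-2-one (LiCl, iPr2NEt, MeCN) should give E-enoyl imide F4. Conjugate addition of the organocopper reagent made from Grignard reagent 3 and CuBr·SMe2 (THF, −40 °C), anti to the phenyl group of the auxiliary in the chelated s-cis conformer, should give adduct F5 with C7–C8 and C7–H in place. LiBH4 should give alcohol F6, Dess–Martin periodinane aldehyde F7, and Ph3P=CH2 diene F8. Cyclodimerisation with the second-generation Grubbs catalyst should give cyclophane diene F9, and hydrogenation over RhCl(PPh3)3 comes back to the route at 26, which TBAF converts into 27 as in the second half of step 14.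

3. Step 11. The bulky carbamate arm may slow productive metathesis, and its carbonyl can chelate the ruthenium carbene from the homoallylic position, so that open-chain oligomers or head-to-head pairs accumulate and do not equilibrate to the cyclic head-to-tail dimer. Fallback: close the ring before the carbamate is introduced. Setting out from alcohol 18, cyclodimerisation with the second-generation Grubbs catalyst should give cyclophane diene diol F10, hydrogenation over RhCl(PPh3)3 saturated diol F11, and twofold carbamoylation (KH, 19, THF) comes back to the route at 22.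

**Further compounds**

F1 | step 13 | 2-{(4R)-4-[4-[(1R,2S)-1-(tert-butyldimethylsilyloxy)-2-methylpent-4-enyl]-2,6-bis(methoxymethoxy)phenyl]-8,8-dimethoxyoct-1-en-4-yl}-4,4,5,5-tetramethyl-1,3,2-dioxaborolane | C=CC[C@@](B2OC(C)(C)C(C)(C)O2)(CCCC(OC)OC)c1c(OCOC)cc(cc1OCOC)[C@H](O[Si](C)(C)C(C)(C)C)[C@@H](C)CC=C
F2 | step 13 | (1R,2S)-1-{4-[(4R)-8,8-dimethoxyoct-1-en-4-yl]-3,5-bis(methoxymethoxy)phenyl}-2-methylpent-4-en-1-ol | C=CC[C@@H](CCCC(OC)OC)c1c(OCOC)cc(cc1OCOC)[C@H](O)[C@@H](C)CC=C
F3 | step 13 | cyclophane (E,E)-diene C1,C1'-diol with 4,4-dimethoxybutyl on each C7, four MOM ethers; (1R,2S,7R) in both halves | C[C@H]1C/C=C/C[C@@H](CCCC(OC)OC)c2c(OCOC)cc(cc2OCOC)[C@H](O)[C@@H](C)C/C=C/C[C@@H](CCCC(OC)OC)c2c(OCOC)cc(cc2OCOC)[C@@H]1O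
F4 | step 14 | (R)-3-[(E)-3-{4-[(1R,2S)-1-(tert-butyldimethylsilyloxy)-2-methylpent-4-enyl]-2,6-bis(methoxymethoxy)phenyl}acryloyl]-4-phenyloxazolidin-2-one | O=C(/C=C/c1c(OCOC)cc(cc1OCOC)[C@H](O[Si](C)(C)C(C)(C)C)[C@@H](C)CC=C)N1[C@H](c2ccccc2)COC1=O
F5 | step 14 | (R)-3-[(3R)-3-{4-[(1R,2S)-1-(tert-butyldimethylsilyloxy)-2-methylpent-4-enyl]-2,6-bis(methoxymethoxy)phenyl}-7,7-dimethoxyheptanoyl]-4-phenyloxazolidin-2-one | O=C(C[C@@H](CCCC(OC)OC)c1c(OCOC)cc(cc1OCOC)[C@H](O[Si](C)(C)C(C)(C)C)[C@@H](C)CC=C)N1[C@H](c2ccccc2)COC1=O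
F6 | step 14 | (3R)-3-{4-[(1R,2S)-1-(tert-butyldimethylsilyloxy)-2-methylpent-4-enyl]-2,6-bis(methoxymethoxy)phenyl}-7,7-dimethoxyheptan-1-ol | OCC[C@@H](CCCC(OC)OC)c1c(OCOC)cc(cc1OCOC)[C@H](O[Si](C)(C)C(C)(C)C)[C@@H](C)CC=C
F7 | step 14 | (3R)-3-{4-[(1R,2S)-1-(tert-butyldimethylsilyloxy)-2-methylpent-4-enyl]-2,6-bis(methoxymethoxy)phenyl}-7,7-dimethoxyheptanal | O=CC[C@@H](CCCC(OC)OC)c1c(OCOC)cc(cc1OCOC)[C@H](O[Si](C)(C)C(C)(C)C)[C@@H](C)CC=C
F8 | step 14 | tert-butyl[(1R,2S)-1-{4-[(4R)-8,8-dimethoxyoct-1-en-4-yl]-3,5-bis(methoxymethoxy)phenyl}-2-methylpent-4-enyloxy]dimethylsilane | C=CC[C@@H](CCCC(OC)OC)c1c(OCOC)cc(cc1OCOC)[C@H](O[Si](C)(C)C(C)(C)C)[C@@H](C)CC=C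
F9 | step 14 | cyclophane (E,E)-diene with 4,4-dimethoxybutyl on each C7, TBS ethers on C1, four MOM ethers; (1R,2S,7R) in both halves | C[C@H]1C/C=C/C[C@@H](CCCC(OC)OC)c2c(OCOC)cc(cc2OCOC)[C@H](O[Si](C)(C)C(C)(C)C)[C@@H](C)C/C=C/C[C@@H](CCCC(OC)OC)c2c(OCOC)cc(cc2OCOC)[C@@H]1O[Si](C)(C)C(C)(C)C
F10 | step 11 | cyclophane (E,E)-diene C7,C7'-diol, TBS ethers on C1, four MOM ethers; (1R,2S,7S) in both halves | C[C@H]1C/C=C/C[C@H](O)c2c(OCOC)cc(cc2OCOC)[C@H](O[Si](C)(C)C(C)(C)C)[C@@H](C)C/C=C/C[C@H](O)c2c(OCOC)cc(cc2OCOC)[C@@H]1O[Si](C)(C)C(C)(C)C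
F11 | step 11 | saturated cyclophane C7,C7'-diol, TBS ethers on C1, four MOM ethers; (1R,2S,7S) in both halves | C[C@H]1CCCC[C@H](O)c2c(OCOC)cc(cc2OCOC)[C@H](O[Si](C)(C)C(C)(C)C)[C@@H](C)CCCC[C@H](O)c2c(OCOC)cc(cc2OCOC)[C@@H]1O[Si](C)(C)C(C)(C)C
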